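The numbers in the tables stem from a simulated flask with constants of no real substance; scatter was added.

Late in oak, target is still climbing while cross product stands at 44.0% of the starting material charged, and that plateau is the thing to watch.

| setting | oak | maple | winter | dusk | spring |
|---|---|---|---|---|---|
| starting material | 10 mM | 10 mM | 10 mM | 10 mM (fed, over 50 h) | 10 mM |
| second substrate | 5 mM | 5 mM | 5.00 mM (fed, over 50 h) | 5.00 mM | 5.00 mM |
| solid reagent | 25 mM | 50 mM | 25.0 mM | 25.0 mM | 25.0 mM |
| remark | run made earlier | run made earlier | all else is in the flask from the start; the feed brings no volume worth counting | all else is in the flask from the start; the feed brings no volume worth counting | everything together at the start |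
| time |  |  | 10 d | 10 d | 10 d |
oak run (percent of the starting material charged)

| time / d | cross product / % | target / % | starting material / % |
|---|---|---|---|
| 0.417 | 36.8 | 1.5 | 61.4 |
| 1.25 | 43.3 | 7.3 | 48.8 |
| 2.00 | 43.8 | 15.0 | 41.2 |
| 3.00 | 43.5 | 24.2 | 32.0 |
| 5.00 | 44.0 | 39.2 | 17.0 |
| 6.00 | 44.0 | 44.2 | 12.0 |

maple run (percent of the starting material charged)

| time / h | cross product / % | target / % | starting material / % |
|---|---|---|---|
| 8.00 | 34.1 | 1.3 | 64.8 |
| 15.0 | 41.1 | 2.6 | 56.4 |
| 25.0 | 43.5 | 6.0 | 51.3 |
| 30.0 | 43.6 | 7.6 | 48.6 |
| 40.0 | 43.3 | 11.0 | 44.4 |
| 50.0 | 43.8 | 15.5 | 40.6 |

(standard deviation of a reading: 0.3 percentage points)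
- the flask with the highest amount of cross product, in percent of the starting material charged ("all alike" if they lie within 1.5 percentage points) (winter / dusk / spring / all alike)
- final cross product, as a percentage of the starting material charged, in winter
- final cross product, as a percentage of the starting material charged, in dusk
- final cross product, as a percentage of the starting material charged, in spring

Second substrate is the limiting reagent of cross product (5.00 mM against 10 mM of starting material), so whatever it loses elsewhere comes straight off cross product. Oak shows the loss:

leak = c(second substrate) charged − c(cross product) = 0.620 mM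

I assume the leak goes to the same dissolved reagent that makes target, and that this reagent leaves the solid at a pace of its own. The readings allow this: maple, with 50 mM of solid, holds 15.5% target at 50.0 h, and oak, with 25 mM, holds 15.0% at 2.00 d.

drip = (leak + c(target)) / time = 1.06 mM d⁻¹

budget over the feed = drip × feed time = 2.21 mM

This drip, the dissolved reagent spent per day on target and leak, on average over the first 2.00 d of oak, lets me turn the question round. For "all alike", a fed flask may leak at most

0.770 mM, which is 34.9% of the budget.

In oak, the leak read at 2.00 d set against the target read at 1.25 d gives second substrate a share of 45.9%, which is more than that, so I expect feeding to cost cross product. At that share I reckon 39.9% cross product for winter. For dusk, where I give second substrate the whole budget, I reckon 27.9%. Spring has the charges of oak, so I expect the plateau of oak there.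

The forecast names spring, with 44% there, 41% in winter and 37% in dusk, above my dusk figure: “Winter falls modestly; dusk falls most”.

Most cross product stands in spring: 43.8%, against 37.0% in winter and 30.4% in dusk.

    starting material + second substrate → cross product (k = 0.332 M⁻¹ min⁻¹)
    starting material + partner → target (k = 0.294 M⁻¹ min⁻¹)
    second substrate + partner → second product (k = 2.79 M⁻¹ min⁻¹)
    solid reagent ⇌ partner, rate k4*(cs4 - [partner]) while solid is left; crystals form when [partner] > cs4 (solubility = 1.40 mM, k = 8.78 × 10⁻⁴ min⁻¹)
    partner → decomposition product (k = 8.15 × 10⁻⁷ min⁻¹)

In dusk, while second substrate was being used up, partner from the solid went to second product and target, 2.69 mM by 2.08 d against my budget of 2.21 mM, and 1.95 mM of that was second product. Winter spent 2.71 mM in the same time, 1.05 mM of it as second product, and by 5.00 d, with second substrate at 0%, its second product stood at 1.30 mM and its cross product at 37.0%.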